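In prostanoid numbering the ring is C8–C12. Its C9(=O)–C10(Cl)=C11H α-chloroenone is the signature of a dichlorocarbene adduct of a silyl enol ether. Deleting C10 leaves an achiral 3-siloxy-3-(oct-2-ynyl)cyclobutanone whose two CH2 groups (C8, C11) are enantiotopic. Everything rests on re-inserting C10. A chiral lithium amide selects C11. CCl2 addition to the resulting siloxycyclobutene, followed by spontaneous opening of the bicyclo[2.1.0]pentane, delivers in one operation the five-membered ring, C10 with its chlorine, the enone and a fixed C12 configuration. An anti-selective boron aldol with the C1–C7 ynal, acetylation, double semihydrogenation and desilylation complete the target.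

Key step: step 7

Numbering: prostanoid numbering is used for all intermediates (C1 = ester carbon, ring = C8–C12, C20 = end of the lower chain).
Assumption: the lithium amide of (R,R)-bis(1-phenylethyl)amine is taken to deprotonate the CH2 group that leads to (S)-12. The sense of induction cannot be derived safely for this 3,3-disubstituted ketone, and if it proves opposite the equally available (S,S)-amine is used in the same step.

Step 1
Reactants: 1 3-[(tert-butyldimethylsilyl)oxy]cyclobutan-1-one; 2 propargyl bromide
Product: 4 3-[(tert-butyldimethylsilyl)oxy]-1-(prop-2-yn-1-yl)cyclobutan-1-ol (cis/trans mixture), via allenylzinc bromide 3 (not isolated)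
Conditions: Zn dust, THF, 0 to 23 °C; aqueous work-up
Reagents that add atoms: none
Why: Barbier-type propargylation in which zinc inserts into 2 to give allenylzinc bromide 3, which adds to the strained, reactive ketone through a cyclic SE2' transition state to give the homopropargylic tertiary alcohol; the cis/trans ratio is of no consequence because both ring stereocentres vanish in step 4.

Step 2
Reactants: 4 3-[(tert-butyldimethylsilyl)oxy]-1-(prop-2-yn-1-yl)cyclobutan-1-ol; 5 1-iodopentane
Product: 7 3-[(tert-butyldimethylsilyl)oxy]-1-(oct-2-yn-1-yl)cyclobutan-1-ol, via dilithio derivative 6 (not isolated)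
Conditions: n-BuLi (2.2 equiv), THF, −78 to 0 °C; DMPU, n-C5H11I, 0 to 23 °C
Reagents that add atoms: none
Why: Acetylide alkylation (SN2 on a primary iodide) in which the acetylide carbon of dianion 6 reacts while the hindered tertiary lithium alkoxide stays inert, so that no extra protecting group is needed and no stereocentre is formed.

Step 3
Reactants: 7 3-[(tert-butyldimethylsilyl)oxy]-1-(oct-2-yn-1-yl)cyclobutan-1-ol
Product: 8 1-(oct-2-yn-1-yl)cyclobutane-1,3-diol (cis/trans mixture)
Conditions: TBAF, THF, 23 °C
Reagents that add atoms: none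
Why: Fluoride-induced cleavage of the secondary silyl ether, driven by the strong Si–F bond, with alkyne and tertiary alcohol inert.

Step 4
Reactants: 8 1-(oct-2-yn-1-yl)cyclobutane-1,3-diol
Product: 9 3-hydroxy-3-(oct-2-yn-1-yl)cyclobutan-1-one
Conditions: Dess–Martin periodinane, CH2Cl2, 0 to 23 °C
Reagents that add atoms: none
Why: Dess–Martin oxidation, selective by necessity because only the secondary alcohol carries a carbinol hydrogen, and non-basic so that retro-aldol opening of the 3-hydroxycyclobutanone is avoided; the product is achiral.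

Step 5
Reactants: 9 3-hydroxy-3-(oct-2-yn-1-yl)cyclobutan-1-one
Product: 10 3-(oct-2-yn-1-yl)-3-[(triethylsilyl)oxy]cyclobutan-1-one (achiral)
Conditions: TESOTf (1.1 equiv), 2,6-lutidine, CH2Cl2, −78 °C
Reagents that add atoms: triethylsilyl trifluoromethanesulfonate CC[Si](CC)(CC)OS(=O)(=O)C(F)(F)F
Why: Silylation of a hindered tertiary alcohol with a silyl triflate and a non-nucleophilic pyridine base at low temperature, which shuts off retro-aldol pathways in the basic steps that follow.

Step 6
Reactants: 10 3-(oct-2-yn-1-yl)-3-[(triethylsilyl)oxy]cyclobutan-1-one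
Product: 12 (S)-3-(oct-2-yn-1-yl)-1,3-bis[(triethylsilyl)oxy]cyclobut-1-ene, via lithium enolate 11 (not isolated)
Conditions: (R,R)-bis(1-phenylethyl)amine, n-BuLi, THF, −78 to 0 °C; then TESCl and 10, −100 °C (internal quench); cold work-up, used at once
Reagents that add atoms: chlorotriethylsilane CC[Si](Cl)(CC)CC
Why: Enantioselective deprotonation of a prochiral 3-substituted cyclobutanone by a C2-symmetric chiral lithium amide under internal silyl quench is a known desymmetrisation in which the amide removes a proton from one of the two enantiotopic CH2 groups, enolate 11 is silylated before it can expel the β-siloxy group, and the placing of the C9=C11 double bond makes C12 stereogenic (S).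

Step 7
Reactants: 12 (S)-3-(oct-2-yn-1-yl)-1,3-bis[(triethylsilyl)oxy]cyclobut-1-ene; 13 chloroform
Product: 15 (S)-2-chloro-4-(oct-2-yn-1-yl)-4-[(triethylsilyl)oxy]cyclopent-2-en-1-one, via dichlorobicyclopentane 14 (not isolated)
Conditions: CHCl3 (2 equiv), KOtBu (1.5 equiv, added in portions), pentane, −40 to 0 °C; pH 7 buffer
Reagents that add atoms: none
Why: KOtBu converts CHCl3 into singlet CCl2, which adds in a concerted [2+1] fashion to the strained, electron-rich C9=C11 enol ether of 12 to give 14; its zero-atom bridge C9–C11 then breaks in a disrotatory electrocyclic opening as the endo chloride leaves (Woodward–Hoffmann–DePuy rule), pushed by the C9 siloxy group and by release of the bicyclopentane strain, and chloride takes the silyl group from the siloxyallyl cation to unveil 15. The closest known reaction type is the dihalocarbene one-carbon ring expansion of cyclic silyl enol ethers to 2-halocycloalk-2-enones, joined to the known spontaneous opening of cyclobutene–dihalocarbene adducts to 2,3-dihalocyclopentenes. The only ring closed by bond formation is the cyclopropane (cheletropic addition across C9=C11); the five-membered ring is not closed but arises by cleavage of the bond shared by the three- and four-membered rings. No new stereocentre survives: C9 and C11 become sp2, so both faces of 12 converge, C12 is never touched, and its S configuration follows only from the side on which C10 enters, which the enol ether regiochemistry of step 6 fixes. The step needs chemoselectivity for the enol ether over the C14–C15 triple bond, secured because alkynes are poor partners for electrophilic CCl2 (the reason the side chain is carried as an alkyne), and a temperature at or below 0 °C so that carbene capture outruns conrotatory opening of the 3-siloxycyclobutene.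

Step 8
Reactants: 16 methyl 7-hydroxyhept-5-ynoate
Product: 17 methyl 7-oxohept-5-ynoate
Conditions: Dess–Martin periodinane, CH2Cl2, 0 to 23 °C
Reagents that add atoms: none
Why: Dess–Martin oxidation of a primary propargylic alcohol stops cleanly at the ynal and leaves the methyl ester untouched.

Step 9
Reactants: 15 (S)-2-chloro-4-(oct-2-yn-1-yl)-4-[(triethylsilyl)oxy]cyclopent-2-en-1-one; 17 methyl 7-oxohept-5-ynoate
Product: 20 methyl (7R)-7-[(1R,2S)-4-chloro-2-(oct-2-yn-1-yl)-5-oxo-2-(triethylsilyloxy)cyclopent-3-en-1-yl]-7-hydroxyhept-5-ynoate, via boron dienolate 18 (not isolated), via boron aldolate 19 (not isolated)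
Conditions: (c-C6H11)2BCl, Et3N, Et2O, −78 to 0 °C; 17, −78 to −20 °C; pH 7 buffer, MeOH, then SiO2
Reagents that add atoms: none
Why: Anti-selective boron aldol reaction in which soft enolisation can only occur at C8 (C12 is quaternary) and gives the ring-locked E(O)-dienolate 18, which reacts with 17 through a chair Zimmerman–Traxler transition state with the alkynyl group equatorial to set the 7,8-anti relationship, while the aldehyde approaches C8 on the face syn to the C12 oxygen and anti to the C13 chain, as 5-oxygenated cyclopentadienes do, which places the two carbon chains trans.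

Step 10
Reactants: 20 methyl (7R)-7-[(1R,2S)-4-chloro-2-(oct-2-yn-1-yl)-5-oxo-2-(triethylsilyloxy)cyclopent-3-en-1-yl]-7-hydroxyhept-5-ynoate
Product: 21 methyl (7R)-7-acetoxy-7-[(1R,2S)-4-chloro-2-(oct-2-yn-1-yl)-5-oxo-2-(triethylsilyloxy)cyclopent-3-en-1-yl]hept-5-ynoate
Conditions: Ac2O, pyridine, CH2Cl2, 0 °C
Reagents that add atoms: acetic anhydride CC(=O)OC(C)=O
Why: Acylation of the secondary propargylic alcohol with retention at C7 under weakly basic conditions without DMAP, chosen to keep E1cB loss of the new β-acetoxy group slow.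

Step 11
Reactants: 21 methyl (7R)-7-acetoxy-7-[(1R,2S)-4-chloro-2-(oct-2-yn-1-yl)-5-oxo-2-(triethylsilyloxy)cyclopent-3-en-1-yl]hept-5-ynoate
Product: 22 methyl (5Z,7S)-7-acetoxy-7-[(1R,2S)-4-chloro-2-[(2Z)-oct-2-en-1-yl]-5-oxo-2-(triethylsilyloxy)cyclopent-3-en-1-yl]hept-5-enoate
Conditions: H2 (1 atm), Pd/CaCO3 poisoned with Pb(OAc)2 (Lindlar catalyst), quinoline, EtOAc, 23 °C, stopped after two equivalents of H2
Reagents that add atoms: none
Why: Lindlar semihydrogenation delivers H2 syn to both disubstituted alkynes and should give the 5Z and 14Z alkenes in one operation, the poisoned palladium surface leaving the hindered trisubstituted chloroenone, the C–Cl bond and the acetate untouched (C7 changes its descriptor from R to S only through the CIP priorities).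

Step 12
Reactants: 22 methyl (5Z,7S)-7-acetoxy-7-[(1R,2S)-4-chloro-2-[(2Z)-oct-2-en-1-yl]-5-oxo-2-(triethylsilyloxy)cyclopent-3-en-1-yl]hept-5-enoate
Product: 23 punaglandin 8
Conditions: HF·pyridine, pyridine, THF, 0 °C
Reagents that add atoms: none
Why: Fluoride-mediated cleavage of the tertiary triethylsilyl ether under buffered acidic conditions, which avoids base-induced retro-aldol opening at C8–C12, epimerisation at C8 and elimination of acetate.

Compound list
1 | 3-[(tert-butyldimethylsilyl)oxy]cyclobutan-1-one | O=C1CC(O[Si](C)(C)C(C)(C)C)C1 | starting material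
2 | propargyl bromide (3-bromoprop-1-yne) | BrCC#C | starting material
3 | allenylzinc bromide | C=C=C[Zn]Br | intermediate
4 | 3-[(tert-butyldimethylsilyl)oxy]-1-(prop-2-yn-1-yl)cyclobutan-1-ol (cis/trans mixture) | C#CCC1(O)CC(O[Si](C)(C)C(C)(C)C)C1 | intermediate
5 | 1-iodopentane | CCCCCI | starting material
6 | dilithio derivative of 4 (lithium alkoxide, lithium acetylide) | [Li]C#CCC1(O[Li])CC(O[Si](C)(C)C(C)(C)C)C1 | intermediate
7 | 3-[(tert-butyldimethylsilyl)oxy]-1-(oct-2-yn-1-yl)cyclobutan-1-ol (cis/trans mixture) | CCCCCC#CCC1(O)CC(O[Si](C)(C)C(C)(C)C)C1 | intermediate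
8 | 1-(oct-2-yn-1-yl)cyclobutane-1,3-diol (cis/trans mixture) | CCCCCC#CCC1(O)CC(O)C1 | intermediate
9 | 3-hydroxy-3-(oct-2-yn-1-yl)cyclobutan-1-one | CCCCCC#CCC1(O)CC(=O)C1 | intermediate
10 | 3-(oct-2-yn-1-yl)-3-[(triethylsilyl)oxy]cyclobutan-1-one (achiral) | CCCCCC#CCC1(O[Si](CC)(CC)CC)CC(=O)C1 | intermediate
11 | lithium enolate of 10, C9=C11 regioisomer, (S) at C12 | CCCCCC#CC[C@@]1(O[Si](CC)(CC)CC)C=C(O[Li])C1 | intermediate
12 | (S)-3-(oct-2-yn-1-yl)-1,3-bis[(triethylsilyl)oxy]cyclobut-1-ene | CCCCCC#CC[C@@]1(O[Si](CC)(CC)CC)C=C(O[Si](CC)(CC)CC)C1 | intermediate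
13 | chloroform | ClC(Cl)Cl | starting material
14 | (3S)-5,5-dichloro-3-(oct-2-yn-1-yl)-1,3-bis[(triethylsilyl)oxy]bicyclo[2.1.0]pentane (either ring-fusion face, both converge) | CCCCCC#CC[C@@]1(O[Si](CC)(CC)CC)C2C(Cl)(Cl)C2(O[Si](CC)(CC)CC)C1 | intermediate
15 | (S)-2-chloro-4-(oct-2-yn-1-yl)-4-[(triethylsilyl)oxy]cyclopent-2-en-1-one | CCCCCC#CC[C@@]1(O[Si](CC)(CC)CC)C=C(Cl)C(=O)C1 | intermediate
16 | methyl 7-hydroxyhept-5-ynoate | COC(=O)CCCC#CCO | starting material
17 | methyl 7-oxohept-5-ynoate | COC(=O)CCCC#CC=O | intermediate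
18 | dicyclohexylboron dienolate of 15 (C8=C9) | CCCCCC#CC[C@@]1(O[Si](CC)(CC)CC)C=C(Cl)C(OB(C2CCCCC2)C2CCCCC2)=C1 | intermediate
19 | dicyclohexylboron aldolate of 20 | CCCCCC#CC[C@@]1(O[Si](CC)(CC)CC)C=C(Cl)C(=O)[C@@H]1[C@H](C#CCCCC(=O)OC)OB(C2CCCCC2)C2CCCCC2 | intermediate
20 | methyl (7R)-7-[(1R,2S)-4-chloro-2-(oct-2-yn-1-yl)-5-oxo-2-(triethylsilyloxy)cyclopent-3-en-1-yl]-7-hydroxyhept-5-ynoate (7,8-anti; C7 chain trans to C13 chain) | CCCCCC#CC[C@@]1(O[Si](CC)(CC)CC)C=C(Cl)C(=O)[C@@H]1[C@H](C#CCCCC(=O)OC)O | intermediate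
21 | methyl (7R)-7-acetoxy-7-[(1R,2S)-4-chloro-2-(oct-2-yn-1-yl)-5-oxo-2-(triethylsilyloxy)cyclopent-3-en-1-yl]hept-5-ynoate | CCCCCC#CC[C@@]1(O[Si](CC)(CC)CC)C=C(Cl)C(=O)[C@@H]1[C@H](C#CCCCC(=O)OC)OC(C)=O | intermediate
22 | methyl (5Z,7S)-7-acetoxy-7-[(1R,2S)-4-chloro-2-[(2Z)-oct-2-en-1-yl]-5-oxo-2-(triethylsilyloxy)cyclopent-3-en-1-yl]hept-5-enoate | CCCCC/C=C\C[C@@]1(O[Si](CC)(CC)CC)C=C(Cl)C(=O)[C@@H]1[C@H](/C=C\CCCC(=O)OC)OC(C)=O | intermediate
23 | punaglandin 8, methyl (5Z,7S)-7-acetoxy-7-[(1R,2S)-4-chloro-2-hydroxy-2-[(2Z)-oct-2-en-1-yl]-5-oxocyclopent-3-en-1-yl]hept-5-enoate | CCCCC/C=C\C[C@@]1(O)C=C(Cl)C(=O)[C@@H]1[C@H](/C=C\CCCC(=O)OC)OC(C)=O | target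

Total step count: 12. Longest linear sequence: 11 steps (steps 1–7 and 9–12).

Steps most likely to fail

Step 7 (ring expansion). Three things may go wrong. The 3-siloxycyclobutene may open in a conrotatory sense to a bis-siloxydiene before the carbene is captured. Alkoxide may cleave the enol silane, with loss of its regiochemical and hence stereochemical information. Trichloromethyl anion or base may attack the freshly released enone.

The fallback sets out from 12, inserts the carbon stepwise with a halogen-free carbenoid and brings chlorine in afterwards. Et2Zn/CH2I2 (Simmons–Smith cyclopropanation) gives the siloxybicyclo[2.1.0]pentane F1. FeCl3 in DMF opens its central bond oxidatively (Ito–Saegusa ring expansion) to the 3-chlorocyclopentanone F2. NaOAc in MeOH eliminates HCl to the enone F3, and t-BuOOH/DBU gives the epoxy ketone F4. Pyridinium chloride opens F4 at C10 to the chlorohydrin F5, which loses water and comes back to the route at 15.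

Step 6 (desymmetrisation). The two enantiotopic CH2 groups may be poorly discriminated, because the two C12 substituents differ little in size and both puckered conformers can react. Silanolate may also be eliminated from the lithium enolate.

The fallback sets out from 10 and replaces asymmetric induction by physical resolution. LDA/TESCl (internal quench, THF, −78 °C) gives, through the racemic lithium enolate F6, the racemic enol ether F7. The conditions of step 7 take F7 through the racemic dichlorobicyclopentane F8 to the racemic chloroenone. Preparative chromatography on a chiral stationary phase (amylose tris(3,5-dimethylphenylcarbamate)) then separates 15 from its (R)-enantiomer F9. The route is rejoined at 15.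

Step 9 (aldol). The anti preference at C7 may erode, because the slim alkynyl group of 17 pays little for an axial position in the chair. Facial selectivity at C8 next to the quaternary C12 may also be incomplete.

The fallback sets out from 15 and 17, accepts the aldol as a mixture of C7 epimers and makes it stereoconvergent at the esterification stage. The syn boron aldolate F10 is hydrolysed to the (7S)-alcohol F11, which is separated from 20 and esterified with inversion (Mitsunobu reaction: AcOH, PPh3, DIAD, toluene, 0 °C). Compound 20 is acetylated with retention as in step 10, and both streams meet at 21.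

Further compounds
F1 | step 7 | (3S)-3-(oct-2-yn-1-yl)-1,3-bis[(triethylsilyl)oxy]bicyclo[2.1.0]pentane | CCCCCC#CC[C@@]1(O[Si](CC)(CC)CC)C2CC2(O[Si](CC)(CC)CC)C1
F2 | step 7 | (4S)-3-chloro-4-(oct-2-yn-1-yl)-4-[(triethylsilyl)oxy]cyclopentan-1-one | CCCCCC#CC[C@@]1(O[Si](CC)(CC)CC)C(Cl)CC(=O)C1
F3 | step 7 | (S)-4-(oct-2-yn-1-yl)-4-[(triethylsilyl)oxy]cyclopent-2-en-1-one | CCCCCC#CC[C@@]1(O[Si](CC)(CC)CC)C=CC(=O)C1
F4 | step 7 | (4S)-4-(oct-2-yn-1-yl)-4-[(triethylsilyl)oxy]-6-oxabicyclo[3.1.0]hexan-2-one | CCCCCC#CC[C@@]1(O[Si](CC)(CC)CC)C2OC2C(=O)C1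
F5 | step 7 | (4S)-2-chloro-3-hydroxy-4-(oct-2-yn-1-yl)-4-[(triethylsilyl)oxy]cyclopentan-1-one | CCCCCC#CC[C@@]1(O[Si](CC)(CC)CC)C(O)C(Cl)C(=O)C1
F6 | step 6 | racemic lithium enolate of 10 | CCCCCC#CCC1(O[Si](CC)(CC)CC)C=C(O[Li])C1
F7 | step 6 | racemic 3-(oct-2-yn-1-yl)-1,3-bis[(triethylsilyl)oxy]cyclobut-1-ene | CCCCCC#CCC1(O[Si](CC)(CC)CC)C=C(O[Si](CC)(CC)CC)C1
F8 | step 6 | racemic 5,5-dichloro-3-(oct-2-yn-1-yl)-1,3-bis[(triethylsilyl)oxy]bicyclo[2.1.0]pentane | CCCCCC#CCC1(O[Si](CC)(CC)CC)C2C(Cl)(Cl)C2(O[Si](CC)(CC)CC)C1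
F9 | step 6 | (R)-2-chloro-4-(oct-2-yn-1-yl)-4-[(triethylsilyl)oxy]cyclopent-2-en-1-one | CCCCCC#CC[C@]1(O[Si](CC)(CC)CC)C=C(Cl)C(=O)C1
F10 | step 9 | dicyclohexylboron aldolate epimeric with 19 at C7 (7,8-syn) | CCCCCC#CC[C@@]1(O[Si](CC)(CC)CC)C=C(Cl)C(=O)[C@@H]1[C@@H](C#CCCCC(=O)OC)OB(C2CCCCC2)C2CCCCC2
F11 | step 9 | methyl (7S)-7-[(1R,2S)-4-chloro-2-(oct-2-yn-1-yl)-5-oxo-2-(triethylsilyloxy)cyclopent-3-en-1-yl]-7-hydroxyhept-5-ynoate | CCCCCC#CC[C@@]1(O[Si](CC)(CC)CC)C=C(Cl)C(=O)[C@@H]1[C@@H](C#CCCCC(=O)OC)O
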